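## Structural features

The target is a (2S)-flavanone: benzene ring A (C4a, C5–C8, C8a) is fused to the dihydropyranone ring C (O1, C2, C3, C4), and the 4-hydroxyphenyl ring B sits on C2. Ring A is fully differentiated: a free hydroxyl on C5 hydrogen-bonded to the C4 carbonyl, a prenyl chain on C6, a methyl ether on C7 and one hydrogen on C8. C2 is the only stereocentre, so the stereochemical problem is purely one of absolute configuration. C2 is benzylic, bonded to O1 and β to the ketone, which makes it labile: enolisation towards C3 can expel the C8a phenoxide (ring opening to the chalcone), and the para oxygen of ring B assists heterolysis of C2–O1. Either path racemises, so base, strong acid and heat must be avoided once ring C exists. The prenyl alkene is the second fragile group: acid can protonate it and close it onto the C5 hydroxyl, and it can take part in any alkene chemistry. The real difficulties are placing the prenyl group between two ring A oxygens that end up different (OH and OMe), and installing C2 so that it survives to the end. The plan exploits the fact that the C3–C4 bond of six-membered ring C links the carbonyl carbon on C4a to the carbon beside the allylic-ether-type centre C2: a vinyl group on C2 and an enol ether on C4a can be joined by metathesis, which forms C3=C4, closes ring C and delivers C4 at the ketone oxidation level.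

## Logic of the disconnections

20 ⇒ 19. The forward step cleaves the O–Si bond on ring B. Keeping this phenol silylated until the end means the preceding Lewis-acid step never meets a free para-hydroxyaryl group on C2. The forward step must free the phenol without forming an enolate of the flavanone, hence fluoride buffered with acetic acid at 0 °C.

19 ⇒ 18. The forward step cleaves the O–CH3 bond at C5. Carrying C5 and C7 as identical methyl ethers makes ring A symmetric in every precursor back to 1, so the prenylation and acylation have no regiochemical ambiguity. The demand is a demethylation that distinguishes the peri ether (chelated to the C4 carbonyl) from the C7 ether and leaves the prenyl alkene and C2 alone.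

18 ⇒ 17. The C4 ketone is traced back to its enol silane; the forward step cleaves the enol O–Si bond and adds a proton at C3. This keeps C4 at the right oxidation level with no redox step. The demand is hydrolysis by acid only, mild enough to spare the aryl silyl ether.

17 ⇒ 16. The C3=C4 bond is cut, opening ring C to a vinyl group on C2 and a 1-silyloxyvinyl group on C4a. This removes the only ring that has to be built and leaves an acyclic aryl ether whose stereocentre is already in place. The forward step must close the six-membered ring faster than dimerisation, faster than any reaction of the prenyl alkene and without double-bond migration at C2.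

16 ⇒ 15. The enol O–Si bond is cut, giving the methyl ketone. The acetyl methyl carries the only acidic α-hydrogens, so the enolisation has one possible direction. The forward step must avoid Lewis acid (the allylic benzylic ether ionises easily) and must not deprotonate C2.

15 ⇒ 10 + 14. The C2–O1 bond is cut, dividing the molecule into a ring A phenol and a ring B allyl electrophile of similar size. This is the point of convergence and the step that creates C2. The forward step needs branched regioselectivity and S configuration, which an iridium phosphoramidite catalyst can supply from the linear carbonate.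

14 ⇒ 13 ⇒ 12 ⇒ 11. The carbonate C–O bond, the alcohol oxidation level and the phenol O–Si bond are taken back in turn to the commercial ester. These are standard functional-group changes; the only demand is that the E alkene and the silyl ether survive the hydride reduction.

10 ⇒ 7 (through 9 and 8). The C4a–acyl bond is cut and the phenol is masked as an acetal ether. The acetyl group is introduced by directed ortho-metalation and acylation because a Friedel–Crafts acylation would expose the prenyl alkene to strong acid. Ring A has only one kind of hydrogen left, so the metalation has a single outcome; the acetal next to the new ketone is then cleaved by dilute acid in the same flask.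

7 ⇒ 6 ⇒ 5. Two protecting-group bonds are exchanged: the acetal ether, which directs metalation to its neighbour, replaces the bulky silyl ether, which blocks its neighbours. Two steps are spent here to make both ring-metalations unambiguous.

5 ⇒ 2 + 3 (through 4), and 2 ⇒ 1. The C6–CH2 bond is cut between the two methoxy groups. The bulky silyl ether on the third oxygen shields the two other ring positions, so lithiation is confined to the site between the methoxy groups. The forward step must alkylate 3 at its primary carbon, not at the tertiary end.

## Other disconnections considered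

Alternative 1: The cut is through C3–C4 and O1–C2, giving 6-hydroxy-2,4-dimethoxy-3-(3-methylbut-2-enyl)benzaldehyde A1 and 4-vinylphenol A2. In the forward step a chiral Brønsted acid (a 3,3'-diaryl-1,1'-binaphthalene-2,2'-diyl hydrogen phosphate) would activate A1 as an ortho-quinone-methide-like hydroxy oxocarbenium ion. A2 would add through its terminal carbon to C4 and the phenolic oxygen would trap the resulting benzylic cation, giving (2S,4S)-2-(4-hydroxyphenyl)-5,7-dimethoxy-6-(3-methylbut-2-enyl)chroman-4-ol A3.
- In its favour: two bonds and ring C in one metal-free operation, no protecting group on ring B, and A1 is one formylation away from 6.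
- Against it: A3 is at the alcohol oxidation level, so a benzylic oxidation is needed in the presence of a free phenol and the prenyl alkene, and the C4 stereocentre is made only to be destroyed. The C4 hydroxyl on a phloroglucinol-type ring should ionise under the same acid and could capture a second A2 or eliminate. C2–O1 is formed under acid with an unprotected para-hydroxyaryl group, where it is reversible, so the enantiomeric purity would be under thermodynamic threat. The prenyl alkene is a competing nucleophile.
- Comparison: on step count this plan is clearly better (roughly half the length) and it uses no silyl groups. On ring A regiochemistry it is equal, since it uses the same symmetric building block, and it still needs the C5 demethylation. On mechanism the chosen plan is safer: C2 is set irreversibly under kinetic control and ring C never meets strong acid.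

Alternative 2: The cut is O1–C8a, leading to (S)-1-[6-fluoro-2,4-dimethoxy-3-(3-methylbut-2-enyl)phenyl]-3-[4-(methoxymethoxy)phenyl]-3-(triethylsilyloxy)propan-1-one A4. Catalytic CsF would remove the silyl group; the C2 alkoxide would add to C8a ortho to the ketone and expel fluoride, which continues the cycle, giving (2S)-5,7-dimethoxy-4'-(methoxymethoxy)-6-prenylflavanone A5.
- In its favour: the C2–O bond is made earlier by a well-developed asymmetric aldol or ketone reduction and is not touched in the ring closure; the ketone is present from the start; no metathesis catalyst is needed; the intermediates contain no ionisable allylic ether.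
- Against it: an alkoxide β to a ketone is necessarily generated, so retro-aldol cleavage and dehydration to the chalcone compete with substitution. The substitution is slow on a ring carrying two methoxy donors and only one activating acyl group. A fluorinated ring A building block must be made regioselectively. The acetal on ring B must later be removed with acid beside the prenyl group, and the C5 demethylation remains.
- Comparison: it is better in the robustness of its intermediates and equal in length and in the need for demethylation. The chosen plan is better mechanistically because metathesis is neutral and generates neither an alkoxide nor an enolate next to the stereocentre.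

Alternative 3: The cut removes ring A, leading to (2S)-6-(2-diazoacetyl)-2-[4-(tert-butyldimethylsilyloxy)phenyl]-2,3-dihydro-4H-pyran-4-one A6 and 1-methoxy-5-methylhex-4-en-1-yne A7. Irradiation of A6 would give a vinylketene by Wolff rearrangement. [2+2] addition to A7, four-electron ring opening, six-electron closure and tautomerisation would give the target's 4'-O-tert-butyldimethylsilyl ether A8, which is the same compound as 19.
- In its favour: the substitution pattern of ring A (free C5 hydroxyl, C6 prenyl, C7 methoxy, C8 hydrogen) is fixed by the mechanism, so no selective demethylation and no aromatic regiochemistry problem arise. A8 is one step from the target.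
- Against it: A6 is an acylated vinylogous ester whose C2 centre can open by retro-oxa-Michael reaction under the base used for diazo transfer. Making it as a single enantiomer with the extra acyl carbon takes several steps. A7 is a volatile, labile alkoxyalkyne. The photochemical and thermal cascade passes through ketenes in the presence of a prenyl alkene.
- Comparison: on ring A regiochemistry and on the endgame (two steps shorter after its key step) this plan is better. On mechanism it carries more risk than a single ring-closing metathesis, and overall length would probably be equal or greater because both A6 and A7 need separate multistep preparation.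

Key step: step 11

Assumption: the (Sa,Sc,Sc) phosphoramidite is taken to give the (S)-ether in step 9, by analogy with the usual sense of induction of this ligand series with aryloxides and cinnamyl-type carbonates; if the sense were opposite here, the mirror-image ligand would be used with no other change.

## Route

Step 1
Reactants: 1 3,5-dimethoxyphenol
Product: 2 (3,5-dimethoxyphenoxy)triisopropylsilane
Conditions: i-Pr3SiCl, imidazole, DMF, rt
Reagents that add atoms: triisopropylsilyl chloride, CC(C)[Si](Cl)(C(C)C)C(C)C
Why: Imidazole-promoted O-silylation of a phenol; the bulky silyl ether is a poor directing group and screens both neighbouring ring positions, which sets up the regiochemistry of step 2.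

Step 2
Reactants: 2 (3,5-dimethoxyphenoxy)triisopropylsilane; 3 prenyl bromide (1-bromo-3-methylbut-2-ene)
Product: 5 [3,5-dimethoxy-4-(3-methylbut-2-enyl)phenoxy]triisopropylsilane, via aryllithium 4 (not isolated)
Conditions: n-BuLi, THF, 0 °C to rt; then CuI (10 mol%), 3, −40 to 0 °C
Reagents that add atoms: none
Why: Directed ortho-metalation at the carbon flanked by the two methoxy groups (the silyl ether blocks the other sites), then copper-catalysed SN2 alkylation at the primary carbon of the allylic bromide, which should give the linear prenyl group.

Step 3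
Reactants: 5 [3,5-dimethoxy-4-(3-methylbut-2-enyl)phenoxy]triisopropylsilane
Product: 6 3,5-dimethoxy-4-(3-methylbut-2-enyl)phenol
Conditions: Bu4NF, THF, 0 °C; aq. NH4Cl
Reagents that add atoms: none
Why: Fluoride cleavage of an aryl silyl ether, driven by the Si–F bond; nothing else in the molecule responds to fluoride.

Step 4
Reactants: 6 3,5-dimethoxy-4-(3-methylbut-2-enyl)phenol
Product: 7 1,3-dimethoxy-5-(methoxymethoxy)-2-(3-methylbut-2-enyl)benzene
Conditions: MeOCH2Cl, i-Pr2NEt, CH2Cl2, 0 °C to rt
Reagents that add atoms: chloromethyl methyl ether, COCCl
Why: O-Alkylation of the phenol to the acetal ether, a strong directing group for the metalation of step 5.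

Step 5
Reactants: 7 1,3-dimethoxy-5-(methoxymethoxy)-2-(3-methylbut-2-enyl)benzene
Product: 10 1-[6-hydroxy-2,4-dimethoxy-3-(3-methylbut-2-enyl)phenyl]ethanone, via aryllithium 8 (not isolated), via acetal-protected ketone 9 (not isolated)
Conditions: n-BuLi, THF, 0 °C; MeC(O)N(OMe)Me, −78 to 0 °C; then 2 M HCl, MeOH, rt (same flask)
Reagents that add atoms: N-methoxy-N-methylacetamide, CC(=O)N(C)OC
Why: Directed ortho-metalation between the acetal ether and a methoxy group (the only kind of ring hydrogen left), acylation with an N-methoxy-N-methylamide (stable chelated adduct, no over-addition), then dilute-acid cleavage of the acetal, which is activated by the neighbouring carbonyl; no strong Lewis acid meets the prenyl alkene.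

Step 6
Reactants: 11 methyl (E)-4-hydroxycinnamate
Product: 12 methyl (E)-3-[4-(tert-butyldimethylsilyloxy)phenyl]prop-2-enoate
Conditions: t-BuMe2SiCl, imidazole, DMF, rt
Reagents that add atoms: tert-butyldimethylsilyl chloride, CC(C)(C)[Si](C)(C)Cl
Why: Standard silylation of a phenol; the silyl ether can be removed at the end under buffered, non-basic conditions.

Step 7
Reactants: 12 methyl (E)-3-[4-(tert-butyldimethylsilyloxy)phenyl]prop-2-enoate
Product: 13 (E)-3-[4-(tert-butyldimethylsilyloxy)phenyl]prop-2-en-1-ol
Conditions: i-Bu2AlH (2.2 equiv), CH2Cl2, −78 °C; aq. potassium sodium tartrate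
Reagents that add atoms: none
Why: 1,2-Reduction of an α,β-unsaturated ester to the allylic alcohol with an aluminium hydride; the alkene geometry and the aryl silyl ether are not affected at low temperature.

Step 8
Reactants: 13 (E)-3-[4-(tert-butyldimethylsilyloxy)phenyl]prop-2-en-1-ol
Product: 14 (E)-3-[4-(tert-butyldimethylsilyloxy)phenyl]prop-2-enyl methyl carbonate
Conditions: ClCO2Me, pyridine, CH2Cl2, 0 °C
Reagents that add atoms: methyl chloroformate, COC(=O)Cl
Why: Acylation of the primary alcohol to the carbonate, the leaving group that iridium ionises in step 9.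

Step 9
Reactants: 10 1-[6-hydroxy-2,4-dimethoxy-3-(3-methylbut-2-enyl)phenyl]ethanone; 14 (E)-3-[4-(tert-butyldimethylsilyloxy)phenyl]prop-2-enyl methyl carbonate
Product: 15 1-[6-{[(1S)-1-[4-(tert-butyldimethylsilyloxy)phenyl]prop-2-en-1-yl]oxy}-2,4-dimethoxy-3-(3-methylbut-2-enyl)phenyl]ethanone
Conditions: [Ir(cod)Cl]2 (2 mol%), (Sa,Sc,Sc)-(1,1'-binaphthalene-2,2'-diyl) N,N-bis(1-phenylethyl)phosphoramidite (4 mol%), pre-activated with n-PrNH2; LiOt-Bu (1.0 equiv), THF, rt
Reagents that add atoms: none
Why: Iridium-catalysed asymmetric allylic etherification with an aryloxide: the cyclometalated monovalent iridium phosphoramidite complex ionises the linear carbonate and the lithium phenoxide attacks the aryl-substituted allyl terminus anti to the metal, giving the branched ether; the ligand decides which allyl face is bound and should set C2 as S.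

Step 10
Reactants: 15 1-[6-{[(1S)-1-[4-(tert-butyldimethylsilyloxy)phenyl]prop-2-en-1-yl]oxy}-2,4-dimethoxy-3-(3-methylbut-2-enyl)phenyl]ethanone
Product: 16 tert-butyl{[1-(6-{[(1S)-1-[4-(tert-butyldimethylsilyloxy)phenyl]prop-2-en-1-yl]oxy}-2,4-dimethoxy-3-(3-methylbut-2-enyl)phenyl)ethenyl]oxy}dimethylsilane
Conditions: KN(SiMe3)2, t-BuMe2SiCl, THF, −78 °C; pH 7 buffer
Reagents that add atoms: tert-butyldimethylsilyl chloride, CC(C)(C)[Si](C)(C)Cl
Why: Kinetic deprotonation of the methyl ketone (its only α-hydrogens) and O-silylation of the potassium enolate; a hindered amide base at low temperature without Lewis acid should spare both the C2 hydrogen and the ionisable allylic ether.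

Step 11
Reactants: 16 tert-butyl{[1-(6-{[(1S)-1-[4-(tert-butyldimethylsilyloxy)phenyl]prop-2-en-1-yl]oxy}-2,4-dimethoxy-3-(3-methylbut-2-enyl)phenyl)ethenyl]oxy}dimethylsilane
Product: 17 (2S)-4-(tert-butyldimethylsilyloxy)-2-[4-(tert-butyldimethylsilyloxy)phenyl]-5,7-dimethoxy-6-(3-methylbut-2-enyl)-2H-chromene
Conditions: RuCl2(=CHPh)(H2IMes)(PCy3) (second-generation Grubbs catalyst, 7 mol%), 1,4-benzoquinone (10 mol%), toluene (0.005 M), 45 °C, argon purge, dark
Reagents that add atoms: none
Why: Ring-closing metathesis of an alkene with a silyl enol ether, the known route from enol silanes to cyclic enol ethers and from allyl aryl ethers to 2H-chromenes. The ruthenium benzylidene first exchanges onto the monosubstituted vinyl group on C2, because the 1,1-disubstituted enol ether and the trisubstituted prenyl alkene initiate far more slowly. The new alkylidene on C3 adds [2+2] to the C4=CH2 enol ether, and cycloreversion of the ruthenacyclobutane gives the C3=C4 bond and a ruthenium methylidene that leaves as ethene on the next turnover. Ring C closes as a six-membered ring by this intramolecular alkylidene transfer, the ortho relationship of the two arms on ring A holding them within reach. No stereocentre is formed: C2 comes from step 9 and none of its four bonds is made or broken. The step needs ring closure to run ahead of dimerisation through the vinyl groups, of any engagement of the prenyl alkene and of double-bond migration at C2; high dilution, the kinetic preference for six-membered closure, the low reactivity of the trisubstituted alkene and 1,4-benzoquinone as a scavenger of ruthenium hydrides should secure this. C4 emerges as an enol silane, at the ketone oxidation level, so no flavanone enolate is generated.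

Step 12
Reactants: 17 (2S)-4-(tert-butyldimethylsilyloxy)-2-[4-(tert-butyldimethylsilyloxy)phenyl]-5,7-dimethoxy-6-(3-methylbut-2-enyl)-2H-chromene
Product: 18 (2S)-2-[4-(tert-butyldimethylsilyloxy)phenyl]-5,7-dimethoxy-6-(3-methylbut-2-enyl)chroman-4-one
Conditions: 1 M HCl (aq), THF, 0 °C
Reagents that add atoms: none
Why: Acid hydrolysis of a silyl enol ether (protonation at C3, loss of silicon from oxygen); the enol silane is far more acid-labile than the aryl silyl ether, and the ketone is released without an enolate that could open ring C.

Step 13
Reactants: 18 (2S)-2-[4-(tert-butyldimethylsilyloxy)phenyl]-5,7-dimethoxy-6-(3-methylbut-2-enyl)chroman-4-one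
Product: 19 (2S)-2-[4-(tert-butyldimethylsilyloxy)phenyl]-5-hydroxy-7-methoxy-6-(3-methylbut-2-enyl)chroman-4-one
Conditions: MgI2·OEt2 (3 equiv), THF, 45 °C; aq. NH4Cl
Reagents that add atoms: none
Why: Chelation-controlled demethylation: magnesium bridges the C4 carbonyl and the peri C5 ether oxygen, and iodide removes that methyl group by SN2; the C7 ether cannot chelate and should remain, and this mild Lewis acid is of a kind used beside prenyl groups.

Step 14
Reactants: 19 (2S)-2-[4-(tert-butyldimethylsilyloxy)phenyl]-5-hydroxy-7-methoxy-6-(3-methylbut-2-enyl)chroman-4-one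
Product: 20 (2S)-5-hydroxy-2-(4-hydroxyphenyl)-7-methoxy-6-(3-methylbut-2-enyl)chroman-4-one
Conditions: Bu4NF, AcOH (1:1), THF, 0 °C
Reagents that add atoms: none
Why: Fluoride cleavage of the aryl silyl ether; the acetic acid buffer protonates the phenoxide as it forms, so ring C is not exposed to base and C2 should keep its configuration.

## Compound list

1 | 3,5-dimethoxyphenol | COc1cc(O)cc(OC)c1 | starting material
2 | (3,5-dimethoxyphenoxy)triisopropylsilane | COc1cc(O[Si](C(C)C)(C(C)C)C(C)C)cc(OC)c1 | intermediate
3 | prenyl bromide (1-bromo-3-methylbut-2-ene) | CC(C)=CCBr | starting material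
4 | [2,6-dimethoxy-4-(triisopropylsilyloxy)phenyl]lithium | [Li]c1c(OC)cc(O[Si](C(C)C)(C(C)C)C(C)C)cc1OC | intermediate
5 | [3,5-dimethoxy-4-(3-methylbut-2-enyl)phenoxy]triisopropylsilane | COc1cc(O[Si](C(C)C)(C(C)C)C(C)C)cc(OC)c1CC=C(C)C | intermediate
6 | 3,5-dimethoxy-4-(3-methylbut-2-enyl)phenol | COc1cc(O)cc(OC)c1CC=C(C)C | intermediate
7 | 1,3-dimethoxy-5-(methoxymethoxy)-2-(3-methylbut-2-enyl)benzene | COCOc1cc(OC)c(CC=C(C)C)c(OC)c1 | intermediate
8 | [2,4-dimethoxy-6-(methoxymethoxy)-3-(3-methylbut-2-enyl)phenyl]lithium | [Li]c1c(OCOC)cc(OC)c(CC=C(C)C)c1OC | intermediate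
9 | 1-[2,4-dimethoxy-6-(methoxymethoxy)-3-(3-methylbut-2-enyl)phenyl]ethanone | CC(=O)c1c(OCOC)cc(OC)c(CC=C(C)C)c1OC | intermediate
10 | 1-[6-hydroxy-2,4-dimethoxy-3-(3-methylbut-2-enyl)phenyl]ethanone | CC(=O)c1c(O)cc(OC)c(CC=C(C)C)c1OC | intermediate
11 | methyl (E)-4-hydroxycinnamate | COC(=O)/C=C/c1ccc(O)cc1 | starting material
12 | methyl (E)-3-[4-(tert-butyldimethylsilyloxy)phenyl]prop-2-enoate | COC(=O)/C=C/c1ccc(O[Si](C)(C)C(C)(C)C)cc1 | intermediate
13 | (E)-3-[4-(tert-butyldimethylsilyloxy)phenyl]prop-2-en-1-ol | OC/C=C/c1ccc(O[Si](C)(C)C(C)(C)C)cc1 | intermediate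
14 | (E)-3-[4-(tert-butyldimethylsilyloxy)phenyl]prop-2-enyl methyl carbonate | COC(=O)OC/C=C/c1ccc(O[Si](C)(C)C(C)(C)C)cc1 | intermediate
15 | 1-[6-{[(1S)-1-[4-(tert-butyldimethylsilyloxy)phenyl]prop-2-en-1-yl]oxy}-2,4-dimethoxy-3-(3-methylbut-2-enyl)phenyl]ethanone | C=C[C@@H](c1ccc(O[Si](C)(C)C(C)(C)C)cc1)Oc1cc(OC)c(CC=C(C)C)c(OC)c1C(C)=O | intermediate
16 | tert-butyl{[1-(6-{[(1S)-1-[4-(tert-butyldimethylsilyloxy)phenyl]prop-2-en-1-yl]oxy}-2,4-dimethoxy-3-(3-methylbut-2-enyl)phenyl)ethenyl]oxy}dimethylsilane | C=C[C@@H](c1ccc(O[Si](C)(C)C(C)(C)C)cc1)Oc1cc(OC)c(CC=C(C)C)c(OC)c1C(=C)O[Si](C)(C)C(C)(C)C | intermediate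
17 | (2S)-4-(tert-butyldimethylsilyloxy)-2-[4-(tert-butyldimethylsilyloxy)phenyl]-5,7-dimethoxy-6-(3-methylbut-2-enyl)-2H-chromene | COc1cc2c(c(OC)c1CC=C(C)C)C(O[Si](C)(C)C(C)(C)C)=C[C@@H](c1ccc(O[Si](C)(C)C(C)(C)C)cc1)O2 | intermediate
18 | (2S)-2-[4-(tert-butyldimethylsilyloxy)phenyl]-5,7-dimethoxy-6-(3-methylbut-2-enyl)chroman-4-one | COc1cc2c(c(OC)c1CC=C(C)C)C(=O)C[C@@H](c1ccc(O[Si](C)(C)C(C)(C)C)cc1)O2 | intermediate
19 | (2S)-2-[4-(tert-butyldimethylsilyloxy)phenyl]-5-hydroxy-7-methoxy-6-(3-methylbut-2-enyl)chroman-4-one | COc1cc2c(c(O)c1CC=C(C)C)C(=O)C[C@@H](c1ccc(O[Si](C)(C)C(C)(C)C)cc1)O2 | intermediate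
20 | (2S)-5-hydroxy-2-(4-hydroxyphenyl)-7-methoxy-6-(3-methylbut-2-enyl)chroman-4-one | COc1cc2c(c(O)c1CC=C(C)C)C(=O)C[C@@H](c1ccc(O)cc1)O2 | target

## Step count and least certain steps

Total step count: 14. Longest linear sequence: 11 steps (steps 1–5 and 9–14, from 1 to 20); the branch from 11 to 14 has 3 steps.

Step 11 (key step). The most likely failure is slow ring closure, because the enol ether sits between two ortho substituents on ring A. The ruthenium alkylidene loaded on the vinyl group then has time to dimerise the substrate or to decay to hydride species that move the C2 vinyl double bond into conjugation, which destroys the stereocentre. Prolonged heating could also racemise 17 by reversible electrocyclic opening of the chromene.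
Fallback: ring C is closed before ring B is attached, and C2 is set by conjugate addition. Phenol 10 is condensed with N,N-dimethylformamide dimethyl acetal (toluene, 90 °C) to (E)-3-(dimethylamino)-1-[6-hydroxy-2,4-dimethoxy-3-(3-methylbut-2-enyl)phenyl]prop-2-en-1-one F1. Brief treatment with dilute HCl in CH2Cl2 cyclises it, with loss of dimethylamine, to 5,7-dimethoxy-6-(3-methylbut-2-enyl)chromen-4-one F2. Asymmetric 1,4-addition of 4-(tert-butyldimethylsilyloxy)phenylboronic acid to F2 with Pd(OCOCF3)2, the enantiomer of 4-tert-butyl-2-(pyridin-2-yl)-4,5-dihydrooxazole that leads to the 2S series, NH4PF6 and water in 1,2-dichloroethane at 60 °C should give 18, where the route is rejoined before step 13.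

Step 9. The most likely failure is re-ionisation of the branched ether by the iridium catalyst: the acyl-stabilised phenoxide is a good leaving group and the 4-silyloxyphenyl group stabilises the allyl complex. The product could then drift to the linear cinnamyl ether and lose enantiomeric purity. C-allylation at the free ring position next to the phenoxide oxygen is a second competing process.
Fallback: the ether is made racemic by a different bond-forming reaction and resolved. Addition of vinylmagnesium bromide to commercial 4-(tert-butyldimethylsilyloxy)benzaldehyde (THF, −78 °C) gives racemic 1-[4-(tert-butyldimethylsilyloxy)phenyl]prop-2-en-1-ol F3. Mitsunobu coupling of F3 with phenol 10 (PPh3, diisopropyl azodicarboxylate, toluene, 0 °C) gives racemic 1-[6-{1-[4-(tert-butyldimethylsilyloxy)phenyl]prop-2-en-1-yloxy}-2,4-dimethoxy-3-(3-methylbut-2-enyl)phenyl]ethanone F4. Preparative chromatography of F4 on a chiral stationary phase returns the S enantiomer, which is 15.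

Step 13. The most likely failure is loss of configurational integrity at C2: magnesium chelation of the C4 carbonyl acidifies C3 and makes O1 a better leaving group, so reversible ring opening to the chalcone can accompany the demethylation. Hydrogen iodide formed adventitiously could also add to the prenyl alkene or close it onto the new C5 hydroxyl.
Fallback: the methyl group is removed before the stereocentre exists, and the C5 oxygen is carried as a silyl ether. The fallback sets out from 10 and comes back to the route at 20.
- Treatment of 10 with MgI2·OEt2 (THF, 45 °C) gives 1-[2,6-dihydroxy-4-methoxy-3-(3-methylbut-2-enyl)phenyl]ethanone F5.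
- Iridium-catalysed etherification of F5 with 14 under the conditions of step 9 should occur at the hydroxyl that is not flanked by the prenyl group. This gives 1-[6-{[(1S)-1-[4-(tert-butyldimethylsilyloxy)phenyl]prop-2-en-1-yl]oxy}-2-hydroxy-4-methoxy-3-(3-methylbut-2-enyl)phenyl]ethanone F6.
- KN(SiMe3)2 (2.2 equiv) and t-BuMe2SiCl silylate both the phenol and the enolate. This gives tert-butyl{[1-(2-(tert-butyldimethylsilyloxy)-6-{[(1S)-1-[4-(tert-butyldimethylsilyloxy)phenyl]prop-2-en-1-yl]oxy}-4-methoxy-3-(3-methylbut-2-enyl)phenyl)ethenyl]oxy}dimethylsilane F7.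
- Ring-closing metathesis as in step 11 gives (2S)-4,5-bis(tert-butyldimethylsilyloxy)-2-[4-(tert-butyldimethylsilyloxy)phenyl]-7-methoxy-6-(3-methylbut-2-enyl)-2H-chromene F8.
- HF·pyridine in THF at 0 °C removes all three silyl groups under acidic conditions and leads directly to 20.

Step 5. The most likely failure is proton transfer in place of acylation: the hindered aryllithium 8 can deprotonate the amide, or the base can metalate the benzylic-allylic CH2 of the prenyl group instead of the ring. During the acid stage, slow addition of methanol or water to the prenyl alkene is a further risk.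
Fallback: the carbonyl carbon is introduced by ortho-formylation without any organolithium. Phenol 6 with MgCl2, Et3N and paraformaldehyde (MeCN, reflux) should give 6-hydroxy-2,4-dimethoxy-3-(3-methylbut-2-enyl)benzaldehyde F9. MeMgBr (2.2 equiv, THF, −78 °C) then gives racemic 2-(1-hydroxyethyl)-3,5-dimethoxy-4-(3-methylbut-2-enyl)phenol F10. Benzylic oxidation of F10 with MnO2 in CH2Cl2 returns 10.

## Further compounds

F1 | step 11 | (E)-3-(dimethylamino)-1-[6-hydroxy-2,4-dimethoxy-3-(3-methylbut-2-enyl)phenyl]prop-2-en-1-one | CN(C)/C=C/C(=O)c1c(O)cc(OC)c(CC=C(C)C)c1OC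
F2 | step 11 | 5,7-dimethoxy-6-(3-methylbut-2-enyl)chromen-4-one | COc1cc2occc(=O)c2c(OC)c1CC=C(C)C
F3 | step 9 | 1-[4-(tert-butyldimethylsilyloxy)phenyl]prop-2-en-1-ol (racemic) | C=CC(O)c1ccc(O[Si](C)(C)C(C)(C)C)cc1
F4 | step 9 | 1-[6-{1-[4-(tert-butyldimethylsilyloxy)phenyl]prop-2-en-1-yloxy}-2,4-dimethoxy-3-(3-methylbut-2-enyl)phenyl]ethanone (racemic) | C=CC(c1ccc(O[Si](C)(C)C(C)(C)C)cc1)Oc1cc(OC)c(CC=C(C)C)c(OC)c1C(C)=O
F5 | step 13 | 1-[2,6-dihydroxy-4-methoxy-3-(3-methylbut-2-enyl)phenyl]ethanone | CC(=O)c1c(O)cc(OC)c(CC=C(C)C)c1O
F6 | step 13 | 1-[6-{[(1S)-1-[4-(tert-butyldimethylsilyloxy)phenyl]prop-2-en-1-yl]oxy}-2-hydroxy-4-methoxy-3-(3-methylbut-2-enyl)phenyl]ethanone | C=C[C@@H](c1ccc(O[Si](C)(C)C(C)(C)C)cc1)Oc1cc(OC)c(CC=C(C)C)c(O)c1C(C)=O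
F7 | step 13 | tert-butyl{[1-(2-(tert-butyldimethylsilyloxy)-6-{[(1S)-1-[4-(tert-butyldimethylsilyloxy)phenyl]prop-2-en-1-yl]oxy}-4-methoxy-3-(3-methylbut-2-enyl)phenyl)ethenyl]oxy}dimethylsilane | C=C[C@@H](c1ccc(O[Si](C)(C)C(C)(C)C)cc1)Oc1cc(OC)c(CC=C(C)C)c(O[Si](C)(C)C(C)(C)C)c1C(=C)O[Si](C)(C)C(C)(C)C
F8 | step 13 | (2S)-4,5-bis(tert-butyldimethylsilyloxy)-2-[4-(tert-butyldimethylsilyloxy)phenyl]-7-methoxy-6-(3-methylbut-2-enyl)-2H-chromene | COc1cc2c(c(O[Si](C)(C)C(C)(C)C)c1CC=C(C)C)C(O[Si](C)(C)C(C)(C)C)=C[C@@H](c1ccc(O[Si](C)(C)C(C)(C)C)cc1)O2
F9 | step 5 | 6-hydroxy-2,4-dimethoxy-3-(3-methylbut-2-enyl)benzaldehyde | COc1cc(O)c(C=O)c(OC)c1CC=C(C)C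
F10 | step 5 | 2-(1-hydroxyethyl)-3,5-dimethoxy-4-(3-methylbut-2-enyl)phenol (racemic) | CC(O)c1c(O)cc(OC)c(CC=C(C)C)c1OC
A1 | alternative 1 | 6-hydroxy-2,4-dimethoxy-3-(3-methylbut-2-enyl)benzaldehyde | COc1cc(O)c(C=O)c(OC)c1CC=C(C)C
A2 | alternative 1 | 4-vinylphenol | C=Cc1ccc(O)cc1
A3 | alternative 1 | (2S,4S)-2-(4-hydroxyphenyl)-5,7-dimethoxy-6-(3-methylbut-2-enyl)chroman-4-ol | COc1cc2c(c(OC)c1CC=C(C)C)[C@@H](O)C[C@@H](c1ccc(O)cc1)O2
A4 | alternative 2 | (S)-1-[6-fluoro-2,4-dimethoxy-3-(3-methylbut-2-enyl)phenyl]-3-[4-(methoxymethoxy)phenyl]-3-(triethylsilyloxy)propan-1-one | COc1cc(F)c(c(OC)c1CC=C(C)C)C(=O)C[C@@H](c1ccc(OCOC)cc1)O[Si](CC)(CC)CC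
A5 | alternative 2 | (2S)-5,7-dimethoxy-4'-(methoxymethoxy)-6-prenylflavanone | COc1cc2c(c(OC)c1CC=C(C)C)C(=O)C[C@@H](c1ccc(OCOC)cc1)O2
A6 | alternative 3 | (2S)-6-(2-diazoacetyl)-2-[4-(tert-butyldimethylsilyloxy)phenyl]-2,3-dihydro-4H-pyran-4-one | [N-]=[N+]=CC(=O)C1=CC(=O)C[C@@H](c2ccc(O[Si](C)(C)C(C)(C)C)cc2)O1
A7 | alternative 3 | 1-methoxy-5-methylhex-4-en-1-yne | COC#CCC=C(C)C
A8 | alternative 3 | 4'-O-tert-butyldimethylsilyl ether of the target | COc1cc2c(c(O)c1CC=C(C)C)C(=O)C[C@@H](c1ccc(O[Si](C)(C)C(C)(C)C)cc1)O2
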